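**Strategy**

The pyrrole ring is cut at N1–C2 and C4–C5. The contiguous bromine-bearing carbons C2, C3 and C4 are traced to the three ring carbons of tetrabromocyclopropene, whose fourth bromine becomes the leaving group for aromatisation; N1, its methyl group and C5 come from N-methylmethanimine, released in the flask from its cyclic trimer. One thermal operation should open the strained ring to a perbrominated vinylcarbene, join it to the imine, close the five-membered ring and expel HBr, giving 2,3,4-tribromo-1-methylpyrrole. The last free ring position, C5, is then brominated. Both partners are bought, so the risk sits in the first step alone.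

Key step: step 1

Assumption: tetrabromocyclopropene 1 is taken as a catalogue compound of specialty suppliers and is handled under argon because it is moisture-sensitive. A lot that has to be made in-house is one known halogen exchange (BBr3) away from tetrachlorocyclopropene. The target has no stereocentre.

**Route**

Step 1
Reactants: 1 tetrabromocyclopropene (1,2,3,3-tetrabromocycloprop-1-ene); 2 1,3,5-trimethyl-1,3,5-triazinane
Product: 7 2,3,4-tribromo-1-methyl-1H-pyrrole, via N-methylmethanimine 3 (not isolated), via bromo(tribromovinyl)carbene 4 (not isolated), via azomethine ylide 5 (not isolated), via 3,3,4,5-tetrabromo-1-methyl-2,3-dihydro-1H-pyrrole 6 (not isolated)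
Conditions: 2 (0.5 equiv, syringe pump over several hours) into 1, powdered anhydrous K2CO3 (3 equiv), 4 Å molecular sieves, PhCl, 130 °C, dry-ice condenser, Ar
Reagents that add atoms: none
Why: Proposed new method: on heating, 1 should open reversibly to the singlet carbene 4, whose electron-poor carbene carbon is intercepted by the nitrogen lone pair of imine 3 (or by an aminal nitrogen of 2, which then sheds two imine units) to give the conjugated ylide 5; the closest known reaction types are the thermal opening of tetrahalocyclopropenes to perhalovinylcarbenes that cyclopropanate alkenes and the formal [3+2] union of metal vinylcarbenes with imines to give dihydropyrroles. The single ring closes by six-electron 1,5-electrocyclisation of the five-atom ylide, which joins the methylene carbon to the dibromomethylene terminus (the C4–C5 bond) after the N–C2 bond has formed. Dihydropyrrole 6 should then ionise at its allylic CBr2 carbon with enamine assistance and lose a C5 proton, the HBr being taken up by K2CO3, so that aromatisation pulls the sequence forward. No stereocentre is created. The step needs chemoselectivity for the carbene manifold over ionisation of 1 to tribromocyclopropenium bromide and N-alkylation, which the non-polar solvent, the low standing concentration of amine and imine from slow addition, and the buffering base are chosen to secure. Regiochemistry is not at stake, because bonding of nitrogen to either end of the three-carbon unit, or initial addition across the C=N bond followed by ring expansion, converges on the same 2,3,4-tribromopyrrole once HBr is lost.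

Step 2
Reactants: 7 2,3,4-tribromo-1-methyl-1H-pyrrole
Product: 8 2,3,4,5-tetrabromo-1-methyl-1H-pyrrole
Conditions: NBS (1.05 equiv), THF, −78 °C to 0 °C, dark; aq. Na2S2O3 work-up
Reagents that add atoms: N-bromosuccinimide, O=C1CCC(=O)N1Br
Why: Electrophilic aromatic bromination of a pyrrole with NBS; C5 is the only ring carbon still bearing hydrogen and is an α-position, the most nucleophilic site of the ring, so one equivalent at low temperature in the dark should substitute it cleanly without touching the N-methyl group.

**Compound list**

1 | tetrabromocyclopropene (1,2,3,3-tetrabromocycloprop-1-ene) | BrC1=C(Br)C1(Br)Br | starting material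
2 | 1,3,5-trimethyl-1,3,5-triazinane | CN1CN(C)CN(C)C1 | starting material
3 | N-methylmethanimine | CN=C | intermediate
4 | bromo(1,2,2-tribromoethenyl)carbene | Br[C]C(Br)=C(Br)Br | intermediate
5 | azomethine ylide, N-methyl-N-methylidene-1,2,3,3-tetrabromoprop-2-en-1-aminium-1-ide | C=[N+](C)[C-](Br)C(Br)=C(Br)Br | intermediate
6 | 3,3,4,5-tetrabromo-1-methyl-2,3-dihydro-1H-pyrrole | CN1CC(Br)(Br)C(Br)=C1Br | intermediate
7 | 2,3,4-tribromo-1-methyl-1H-pyrrole | Cn1cc(Br)c(Br)c1Br | intermediate
8 | 2,3,4,5-tetrabromo-1-methyl-1H-pyrrole | Cn1c(Br)c(Br)c(Br)c1Br | target

**Step count and risks**

Total step count: 2
Longest linear sequence: 2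

The route has only two steps, so both are ranked.

1. Step 1 (new method). Ionisation of 1 to the cyclopropenium bromide and quaternisation at amine nitrogen may outrun thermal ring opening. The trimer may also release too little monomeric imine at this temperature, or the carbene may be consumed by oligomerisation or by addition to the product ring. Fallback in known chemistry: no numbered compound lies ahead of the first step, so the fallback sets 1 and 2 aside and sets out from purchased 1-methyl-1H-pyrrole F1. It installs all four bromines by electrophilic substitution on a ready-made ring instead of building the ring. With NBS (4.2 equiv) in THF from −78 °C to room temperature in the dark, the bromination should pass through 2-bromo-1-methyl-1H-pyrrole F2, 2,5-dibromo-1-methyl-1H-pyrrole F3 and 2,3,5-tribromo-1-methyl-1H-pyrrole F4, none of them isolated. It rejoins the route at target 8 and makes step 2 unnecessary.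

2. Step 2. HBr-mediated migration or loss of ring bromine, oxidative degradation of the electron-rich ring, or radical bromination at the N-methyl group may erode the conversion. Fallback: from 7, electrophilic substitution is replaced by directed deprotonation. TMPMgCl·LiCl (2,2,6,6-tetramethylpiperidin-1-ylmagnesium chloride–lithium chloride) in THF at −30 °C should magnesiate the only ring C–H to give (3,4,5-tribromo-1-methyl-1H-pyrrol-2-yl)magnesium chloride F5. Quenching the carbon–magnesium bond with 1,2-dibromo-1,1,2,2-tetrachloroethane returns to the route at 8.

**Further compounds**

F1 | step 1 | 1-methyl-1H-pyrrole (purchased) | Cn1cccc1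
F2 | step 1 | 2-bromo-1-methyl-1H-pyrrole | Cn1cccc1Br
F3 | step 1 | 2,5-dibromo-1-methyl-1H-pyrrole | Cn1c(Br)ccc1Br
F4 | step 1 | 2,3,5-tribromo-1-methyl-1H-pyrrole | Cn1c(Br)cc(Br)c1Br
F5 | step 2 | (3,4,5-tribromo-1-methyl-1H-pyrrol-2-yl)magnesium chloride | Cn1c([Mg]Cl)c(Br)c(Br)c1Br
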